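## Retrosynthetic overview
1. The phenol is freed last by aminolysis of an aryl acetate. Before that, O4 is acylated with 4-acetoxycinnamoyl chloride, so no tertiary alcohol ever has to be acetylated.
2. Key disconnection is C3–C4. Both carbons are carbonyl carbons in their precursors: C2 of methyl vinyl ketone and C1 of 4-methylpent-3-enal. The ketone carbon is made nucleophilic as the γ-carbon of an (E)-γ-acetoxy-γ-methylallylboronate, a stereocontrolled cross-pinacol equivalent.
3. The boronate comes from 1,4-hydroboration of 2-acetoxybutadiene, itself made from methyl vinyl ketone and isopropenyl acetate. The aldehyde comes from 4-methylpent-3-en-1-ol.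
4. Both stereocentres are set in the one C–C bond-forming step. The E geometry and a chair transition state give the anti pattern, and (R)-TRIP directs Re-face attack to give 4S and therefore 3R.
5. No ring is formed. The benzene ring is bought with 4-acetoxycinnamic acid.

Assumption: the SMILES is read as the (3R,4S) isomer (O3 and O4 anti when C2–C3–C4–C5 is drawn zigzag) with an E coumarate. The Re-face preference of (R)-TRIP is taken from its known behaviour with allyl and crotyl pinacolboronates, and the S catalyst is equally available if the sense is reversed.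

## Route

Step 1
Reactants: 1 methyl vinyl ketone (but-3-en-2-one); 2 isopropenyl acetate (prop-1-en-2-yl acetate)
Product: 3 buta-1,3-dien-2-yl acetate (2-acetoxybuta-1,3-diene)
Conditions: cat. p-TsOH·H2O, hydroquinone (inhibitor), neat, 95 °C, acetone distilled off; then distillation under reduced pressure
Reagents that add atoms: none
Why: Acid-catalysed enol-ester exchange works because 1 can enolise only towards its methyl group and removal of acetone drives the equilibrium; no stereocentre is formed.

Step 2
Reactants: 3 buta-1,3-dien-2-yl acetate; 4 pinacolborane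
Product: 5 (E)-4-(4,4,5,5-tetramethyl-1,3,2-dioxaborolan-2-yl)but-2-en-2-yl acetate (OAc trans and CH3 cis to CH2B)
Conditions: Ni(cod)2 (2.5 mol %), PCy3 (2.5 mol %), toluene, rt, 3 h; short silica plug or Kugelrohr distillation
Reagents that add atoms: none
Why: Proposed new method: the known Ni(cod)2/PCy3-catalysed 1,4-hydroboration of 1,3-dienes (established for alkyl-substituted dienes) is extended to a 2-acyloxy diene; zerovalent nickel binds 3 in its s-cis η4 form, H goes to C1 (the terminus next to the oxygenated carbon, the regiochemistry also seen in the known cobalt-catalysed 1,4-hydrovinylation of 2-silyloxy dienes) to give the 1-acetoxy-1-methyl π-allyl, and C–B reductive elimination at the unsubstituted terminus freezes the s-cis geometry so that CH3 is cis and OAc trans to CH2B (E), while at rt this should outrun nickel insertion into the vinylic C–OAc bond, which normally needs heat.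

Step 3
Reactants: 6 4-methylpent-3-en-1-ol
Product: 7 4-methylpent-3-enal
Conditions: Dess–Martin periodinane, CH2Cl2, 0 °C to rt; cold filtration, careful concentration, used the same day as a toluene solution
Reagents that add atoms: none
Why: Dess–Martin oxidation is fast and base-free, so the β,γ-unsaturated aldehyde is obtained without migration of the double bond into conjugation; no stereocentre is formed.

Step 4
Reactants: 5 (E)-γ-acetoxy-γ-methylallylboronate; 7 4-methylpent-3-enal
Product: 9 (3R,4S)-4-hydroxy-3,7-dimethylocta-1,6-dien-3-yl acetate, via pinacol borate ester 8 (not isolated)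
Conditions: (R)-TRIP [(R)-3,3'-bis(2,4,6-triisopropylphenyl)-1,1'-binaphthyl-2,2'-diyl hydrogen phosphate] (10 mol %), 4 Å MS, toluene, −30 °C, 48 h; then pH 7 buffer
Reagents that add atoms: none
Why: Proposed new method: chiral-phosphoric-acid-catalysed allylboration, known for allyl, crotyl, γ,γ-dialkyl and γ-alkoxyallyl pinacolboronates, is extended to a γ-acetoxy-γ-methyl reagent in which the former carbonyl carbon of 1 attacks the carbonyl carbon of 7; the closed chair (Zimmerman–Traxler) transition state places the chain of 7 and the E-positioned OAc equatorial and CH3 axial, which gives the anti 3,4-dioxygen pattern, while (R)-TRIP, hydrogen-bonded to the pseudoaxial boronate oxygen and the formyl C–H, exposes the Re face of 7, setting 4S and hence 3R.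

Step 5
Reactants: 10 (E)-4-acetoxycinnamic acid; 9 (3R,4S)-4-hydroxy-3,7-dimethylocta-1,6-dien-3-yl acetate
Product: 12 (3R,4S)-3-acetoxy-3,7-dimethylocta-1,6-dien-4-yl (E)-3-(4-acetoxyphenyl)acrylate, via 4-acetoxycinnamoyl chloride 11 (not isolated)
Conditions: 10, (COCl)2, cat. DMF, CH2Cl2, 0 °C to rt, evaporate; then 9, pyridine, DMAP (10 mol %), CH2Cl2, 0 °C
Reagents that add atoms: oxalyl chloride, O=C(Cl)C(=O)Cl (gives the chlorine of 11)
Why: Acid chloride formation followed by DMAP-catalysed acylation (nucleophilic catalysis) esterifies the only free hydroxyl quickly at 0 °C, faster than acetyl migration from O3 to O4, and no C–O bond at C3 or C4 is broken, so both stereocentres and the E alkene are kept.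

Step 6
Reactants: 12 (3R,4S)-3-acetoxy-3,7-dimethylocta-1,6-dien-4-yl (E)-3-(4-acetoxyphenyl)acrylate
Product: 13 (3R,4S)-3-acetoxy-3,7-dimethylocta-1,6-dien-4-yl (E)-3-(4-hydroxyphenyl)acrylate (target)
Conditions: pyrrolidine (1.5 equiv), CH2Cl2, 0 °C, 30 min; dilute citric acid wash
Reagents that add atoms: none
Why: Chemoselective aminolysis works because an aryl acetate is a far better acyl donor than the hindered tertiary alkyl acetate or the conjugated coumarate, a selectivity well established for 4-acetoxycinnamate esters; the stereocentres are untouched.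

## Compound list
1 | methyl vinyl ketone | CC(=O)C=C | starting material
2 | isopropenyl acetate | CC(=C)OC(C)=O | starting material
3 | buta-1,3-dien-2-yl acetate | C=CC(=C)OC(C)=O | intermediate
4 | pinacolborane | CC1(C)OBOC1(C)C | starting material
5 | (E)-4-(4,4,5,5-tetramethyl-1,3,2-dioxaborolan-2-yl)but-2-en-2-yl acetate | CC(=O)O/C(C)=C/CB1OC(C)(C)C(C)(C)O1 | intermediate
6 | 4-methylpent-3-en-1-ol | CC(C)=CCCO | starting material
7 | 4-methylpent-3-enal | CC(C)=CCC=O | intermediate
8 | pinacol borate ester of 9 (O4–Bpin), not isolated | C=C[C@@](C)(OC(C)=O)[C@H](CC=C(C)C)OB1OC(C)(C)C(C)(C)O1 | intermediate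
9 | (3R,4S)-4-hydroxy-3,7-dimethylocta-1,6-dien-3-yl acetate | C=C[C@@](C)(OC(C)=O)[C@H](CC=C(C)C)O | intermediate
10 | (E)-4-acetoxycinnamic acid | CC(=O)Oc1ccc(/C=C/C(=O)O)cc1 | starting material
11 | (E)-4-acetoxycinnamoyl chloride, not isolated | CC(=O)Oc1ccc(/C=C/C(=O)Cl)cc1 | intermediate
12 | (3R,4S)-3-acetoxy-3,7-dimethylocta-1,6-dien-4-yl (E)-3-(4-acetoxyphenyl)acrylate | C=C[C@@](C)(OC(C)=O)[C@H](CC=C(C)C)OC(=O)/C=C/c1ccc(OC(C)=O)cc1 | intermediate
13 | (3R,4S)-3-acetoxy-3,7-dimethylocta-1,6-dien-4-yl (E)-3-(4-hydroxyphenyl)acrylate | C=C[C@@](C)(OC(C)=O)[C@H](CC=C(C)C)OC(=O)/C=C/c1ccc(O)cc1 | target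

## Step count and risks
Total step count: 6.
Longest linear sequence: 5 steps (1 → 3 → 5 → 9 → 12 → 13). Step 3 is the one-step side branch.

**Step 2 (1,4-hydroboration of the acetoxy diene).**
- Possible failures: H delivered to C4 and B to C1, which gives the 2-acetoxycrotylboronate; nickel insertion into the C–OAc bond; or polymerisation of 3.
- The fallback sets out from 1 and comes back at 5. It makes the C–B bond by allylic substitution instead of hydrometallation.
- ZnCl2-catalysed 1,4-addition of acetyl bromide to 1 (CH2Cl2, −20 °C) gives (E)-4-bromobut-2-en-2-yl acetate F1. Its Z isomer forms alongside and is removed by fractional distillation or chromatography.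
- Pd2(dba)3-catalysed borylation of F1 with B2pin2 (THF, 40 °C) puts boron on the unsubstituted allyl terminus and gives 5. Any Z material that forms is removed at this stage, or later as the syn diastereomer of 9.

**Step 4 (catalytic asymmetric acetoxyallylboration).**
- Possible failures: the hindered, electron-poor boronate may add too slowly; the ee may be too low with an unbranched aliphatic aldehyde; or the acid may conjugate 7.
- The fallback sets out from 1, uses 4, 7 and 11 as in the main route, and comes back at 12. It carries a silyl ether rather than the acetate through the C–C bond formation and installs the tertiary acetate last.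
- TESOTf and Et3N (CH2Cl2, 0 °C) convert 1 into 2-(triethylsilyloxy)buta-1,3-diene F2.
- The same Ni(cod)2/PCy3 hydroboration with 4 gives (E)-triethyl{[4-(4,4,5,5-tetramethyl-1,3,2-dioxaborolan-2-yl)but-2-en-2-yl]oxy}silane F3. This is a much more electron-rich reagent of the known anti-selective (E)-γ-silyloxyallylboronate type.
- With 7 and (R)-TRIP, F3 gives the pinacol borate ester F4. Buffer work-up then gives (3R,4S)-3,7-dimethyl-3-(triethylsilyloxy)octa-1,6-dien-4-ol F5.
- Acylation of F5 with 11 (pyridine, DMAP) gives (3R,4S)-3,7-dimethyl-3-(triethylsilyloxy)octa-1,6-dien-4-yl (E)-3-(4-acetoxyphenyl)acrylate F6.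
- HF·pyridine (THF, 0 °C) frees (3R,4S)-3-hydroxy-3,7-dimethylocta-1,6-dien-4-yl (E)-3-(4-acetoxyphenyl)acrylate F7.
- Ac2O, Et3N and DMAP (CH2Cl2, rt) acetylate the tertiary alcohol, as is known for linalool, to give 12.

**Step 5 (acylation of 9).**
- Possible failure: base-promoted acetyl shift from O3 to O4 may compete with acylation of the hindered secondary alcohol. This would leave an unreactive tertiary alcohol.
- The fallback sets out from 9 and comes back at 13. It acylates without base and builds the cinnamate double bond afterwards, so no phenol protection is needed.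
- Heating 9 with Meldrum's acid (toluene, 100 °C) gives 3-{[(3R,4S)-3-acetoxy-3,7-dimethylocta-1,6-dien-4-yl]oxy}-3-oxopropanoic acid F8.
- Knoevenagel–Doebner condensation of F8 with 4-hydroxybenzaldehyde (pyridine, cat. piperidine, 50 °C) gives the E coumarate 13 directly, with loss of carbon dioxide.

## Further compounds
F1 | step 2 | (E)-4-bromobut-2-en-2-yl acetate | CC(=O)O/C(C)=C/CBr
F2 | step 4 | 2-(triethylsilyloxy)buta-1,3-diene | C=CC(=C)O[Si](CC)(CC)CC
F3 | step 4 | (E)-triethyl{[4-(4,4,5,5-tetramethyl-1,3,2-dioxaborolan-2-yl)but-2-en-2-yl]oxy}silane | CC[Si](CC)(CC)O/C(C)=C/CB1OC(C)(C)C(C)(C)O1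
F4 | step 4 | pinacol borate ester of F5 (O4–Bpin) | C=C[C@@](C)(O[Si](CC)(CC)CC)[C@H](CC=C(C)C)OB1OC(C)(C)C(C)(C)O1
F5 | step 4 | (3R,4S)-3,7-dimethyl-3-(triethylsilyloxy)octa-1,6-dien-4-ol | C=C[C@@](C)(O[Si](CC)(CC)CC)[C@H](CC=C(C)C)O
F6 | step 4 | (3R,4S)-3,7-dimethyl-3-(triethylsilyloxy)octa-1,6-dien-4-yl (E)-3-(4-acetoxyphenyl)acrylate | C=C[C@@](C)(O[Si](CC)(CC)CC)[C@H](CC=C(C)C)OC(=O)/C=C/c1ccc(OC(C)=O)cc1
F7 | step 4 | (3R,4S)-3-hydroxy-3,7-dimethylocta-1,6-dien-4-yl (E)-3-(4-acetoxyphenyl)acrylate | C=C[C@@](C)(O)[C@H](CC=C(C)C)OC(=O)/C=C/c1ccc(OC(C)=O)cc1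
F8 | step 5 | 3-{[(3R,4S)-3-acetoxy-3,7-dimethylocta-1,6-dien-4-yl]oxy}-3-oxopropanoic acid | C=C[C@@](C)(OC(C)=O)[C@H](CC=C(C)C)OC(=O)CC(=O)O
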